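Retrosynthetic cuts, in order: O5–Si (protecting group); C4–C4a (ring C, acyl carbon to ring A); C2–H (from a C2=C3 enol ether); O1–C2 (phenol to ynoate); C2–C1' (ynoate to ring B); C8–prenyl.
Forward: the ring A phenol is made by silylation, MOM protection, lithiation/prenylation between the MOM and methoxy oxygens, and MOM removal. The ring B ynoate is made by Sonogashira coupling. The two are joined at O1–C2 by oxa-Michael addition; the enoate is reduced, the ester hydrolysed, ring C closed last, and the silyl ether removed.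
Stereochemistry: the only stereocentre, C2 (S), is set by ligand-controlled CuH conjugate reduction of the (Z)-β-aryloxy enoate; no later step breaks a bond to C2.
Enabling feature: C4a of ring A is ortho to O1 and to the O5 silyl ether and para to the C7 methoxy group. It is the only hydrogen-bearing carbon ortho to O1, because C8 holds the prenyl group. On ring B both carbons ortho to C1' carry methoxy groups, so the acyl carbon C4 can only close the six-membered ring C.

Key step: step 9

Remark: the facial preference of (DTBM-SEGPHOS)CuH for a β-aryloxy cinnamate is assumed by analogy with β-aryl enoates; the (S)-ligand is written in step 7, and its antipode would be used if a pilot reduction delivers the (3R)-ester.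

Step 1
Reactants: 1 5-methoxybenzene-1,3-diol
Product: 2 3-methoxy-5-(triisopropylsilyloxy)phenol
Conditions: TIPSCl (0.95 equiv), imidazole, DMF, 0 °C to rt
Reagents that add atoms: triisopropylsilyl chloride, CC(C)[Si](Cl)(C(C)C)C(C)C
Why: Silyl ether formation run as a statistical monoprotection of a symmetrical resorcinol, from which unreacted diol and the bis-silyl ether should be removable by chromatography.

Step 2
Reactants: 2 3-methoxy-5-(triisopropylsilyloxy)phenol
Product: 3 triisopropyl[3-methoxy-5-(methoxymethoxy)phenoxy]silane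
Conditions: MOMCl, i-Pr2NEt, CH2Cl2, 0 °C to rt
Reagents that add atoms: chloromethyl methyl ether, COCCl
Why: O-Alkylation of the remaining phenol (MOM ether formation) under amine base leaves the aryl silyl ether intact and installs the group that will direct metalation.

Step 3
Reactants: 3 triisopropyl[3-methoxy-5-(methoxymethoxy)phenoxy]silane; 4 1-bromo-3-methylbut-2-ene
Product: 6 triisopropyl[3-methoxy-5-(methoxymethoxy)-4-(3-methylbut-2-enyl)phenoxy]silane, via aryllithium 5 (not isolated)
Conditions: n-BuLi, THF, 0 °C; then CuI (10 mol%), 4, −78 °C to rt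
Reagents that add atoms: none
Why: Directed ortho-metalation should occur at the ring CH flanked by the coordinating MOM and methoxy oxygens, because the bulky, non-coordinating silyloxy group shields its own neighbours, and copper-catalysed allylic substitution on the primary bromide then gives the linear prenyl arene.

Step 4
Reactants: 6 triisopropyl[3-methoxy-5-(methoxymethoxy)-4-(3-methylbut-2-enyl)phenoxy]silane
Product: 7 3-methoxy-2-(3-methylbut-2-enyl)-5-(triisopropylsilyloxy)phenol
Conditions: HCl (0.5 M in MeOH), rt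
Reagents that add atoms: none
Why: Acid-catalysed acetal methanolysis of the aryl MOM ether should outpace both cleavage of the aryl triisopropylsilyl ether and cyclisation of the ortho-prenyl phenol to a chroman in dilute acid at room temperature.

Step 5
Reactants: 8 2-iodo-1,3,5-trimethoxybenzene; 9 methyl prop-2-ynoate
Product: 10 methyl 3-(2,4,6-trimethoxyphenyl)prop-2-ynoate
Conditions: Pd(PPh3)2Cl2 (3 mol%), CuI (6 mol%), K2CO3, THF, 60 °C, 9 in excess
Reagents that add atoms: none
Why: Sonogashira coupling with an inorganic base instead of an amine, so that the propiolate is not consumed by conjugate addition while the electron-rich aryl iodide still undergoes oxidative addition.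

Step 6
Reactants: 7 3-methoxy-2-(3-methylbut-2-enyl)-5-(triisopropylsilyloxy)phenol; 10 methyl 3-(2,4,6-trimethoxyphenyl)prop-2-ynoate
Product: 11 methyl (2Z)-3-[3-methoxy-2-(3-methylbut-2-enyl)-5-(triisopropylsilyloxy)phenoxy]-3-(2,4,6-trimethoxyphenyl)prop-2-enoate
Conditions: K2CO3 (0.5 equiv), dry DMF, 50–60 °C
Reagents that add atoms: none
Why: Base-mediated oxa-Michael addition of the phenoxide to the ynoate proceeds by anti addition, placing the aryloxy group cis to the ester, so the (Z)-enol ether is expected as the kinetic isomer and is purified to a single geometry before reduction.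

Step 7
Reactants: 11 methyl (2Z)-3-[3-methoxy-2-(3-methylbut-2-enyl)-5-(triisopropylsilyloxy)phenoxy]-3-(2,4,6-trimethoxyphenyl)prop-2-enoate
Product: 12 methyl (3S)-3-[3-methoxy-2-(3-methylbut-2-enyl)-5-(triisopropylsilyloxy)phenoxy]-3-(2,4,6-trimethoxyphenyl)propanoate
Conditions: Cu(OAc)2·H2O (5 mol%), (S)-DTBM-SEGPHOS (5.5 mol%), (EtO)2MeSiH, t-BuOH, toluene, 0 °C to rt
Reagents that add atoms: none
Why: CuH asymmetric conjugate reduction, in which the bisphosphine-ligated CuH delivers hydride to one face of C3 of the geometrically pure enoate and so sets the (S) centre, t-BuOH protonates the copper enolate before it can expel aryloxide, and the isolated prenyl alkene is not a substrate.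

Step 8
Reactants: 12 methyl (3S)-3-[3-methoxy-2-(3-methylbut-2-enyl)-5-(triisopropylsilyloxy)phenoxy]-3-(2,4,6-trimethoxyphenyl)propanoate
Product: 14 (3S)-3-[3-methoxy-2-(3-methylbut-2-enyl)-5-(triisopropylsilyloxy)phenoxy]-3-(2,4,6-trimethoxyphenyl)propanoic acid, via trimethylstannyl ester 13 (not isolated)
Conditions: Me3SnOH, 1,2-dichloroethane, 60 °C; then cold 0.05 M aq. HCl wash
Reagents that add atoms: trimethyltin hydroxide, C[Sn](C)(C)O
Why: Methyl ester hydrolysis with Me3SnOH, a near-neutral hydroxide donor that should neither enolise the ester (so no β-elimination of aryloxide and no change at C3) nor cleave the aryl silyl ether as aqueous alkali might.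

Step 9
Reactants: 14 (3S)-3-[3-methoxy-2-(3-methylbut-2-enyl)-5-(triisopropylsilyloxy)phenoxy]-3-(2,4,6-trimethoxyphenyl)propanoic acid
Product: 16 (2S)-7-methoxy-8-(3-methylbut-2-enyl)-2-(2,4,6-trimethoxyphenyl)-5-(triisopropylsilyloxy)chroman-4-one, via acid chloride 15 (not isolated)
Conditions: 1-chloro-N,N,2-trimethylpropenylamine (1.05 equiv), CH2Cl2, 0 °C; then 2,6-di-tert-butyl-4-methylpyridine, ZnCl2 (1 M in Et2O), −40 to 0 °C
Reagents that add atoms: none
Why: The α-chloroenamine turns the acid into acid chloride 15 without releasing acid, ZnCl2 then polarises the C–Cl bond, C4a of ring A attacks the acyl carbon, and the arenium ion gives its proton to the hindered pyridine. This is an intramolecular Friedel–Crafts acylation of a 3-aryloxypropanoyl chloride, the established route to chroman-4-ones. Ring C closes in a 6-exo-trig mode at the activated acyl carbon, the carbonyl π bond staying outside the new ring. No stereocentre is created, and C2 keeps its (S) configuration because neither of its bonds is broken. Site selectivity is fixed by the substrate: C8 is blocked by the prenyl group, C6 cannot reach the acyl carbon, and both ortho carbons of ring B are methoxylated, so no indanone can form. The chemoselectivity needed is acylation faster than ionisation of the C2–O1 benzylic ether, which the high nucleophilicity of the doubly ortho, para-oxygenated C4a, the mild Lewis acid, the proton scavenger and the low temperature are chosen to secure.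

Step 10
Reactants: 16 (2S)-7-methoxy-8-(3-methylbut-2-enyl)-2-(2,4,6-trimethoxyphenyl)-5-(triisopropylsilyloxy)chroman-4-one
Product: 17 (2S)-5-hydroxy-7-methoxy-8-(3-methylbut-2-enyl)-2-(2,4,6-trimethoxyphenyl)chroman-4-one
Conditions: TBAF, AcOH, THF, 0 °C
Reagents that add atoms: none
Why: Fluoride-mediated desilylation of the aryl silyl ether, buffered with acetic acid so that no phenoxide or enolate persists that could open ring C by retro-oxa-Michael reaction and scramble C2.

Compound list
1 | 5-methoxybenzene-1,3-diol | COc1cc(O)cc(O)c1 | starting material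
2 | 3-methoxy-5-(triisopropylsilyloxy)phenol | COc1cc(O)cc(O[Si](C(C)C)(C(C)C)C(C)C)c1 | intermediate
3 | triisopropyl[3-methoxy-5-(methoxymethoxy)phenoxy]silane | COCOc1cc(OC)cc(O[Si](C(C)C)(C(C)C)C(C)C)c1 | intermediate
4 | 1-bromo-3-methylbut-2-ene | CC(C)=CCBr | starting material
5 | [2-methoxy-6-(methoxymethoxy)-4-(triisopropylsilyloxy)phenyl]lithium | COCOc1cc(O[Si](C(C)C)(C(C)C)C(C)C)cc(OC)c1[Li] | intermediate
6 | triisopropyl[3-methoxy-5-(methoxymethoxy)-4-(3-methylbut-2-enyl)phenoxy]silane | COCOc1cc(O[Si](C(C)C)(C(C)C)C(C)C)cc(OC)c1CC=C(C)C | intermediate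
7 | 3-methoxy-2-(3-methylbut-2-enyl)-5-(triisopropylsilyloxy)phenol | COc1cc(O[Si](C(C)C)(C(C)C)C(C)C)cc(O)c1CC=C(C)C | intermediate
8 | 2-iodo-1,3,5-trimethoxybenzene | COc1cc(OC)c(I)c(OC)c1 | starting material
9 | methyl prop-2-ynoate | COC(=O)C#C | starting material
10 | methyl 3-(2,4,6-trimethoxyphenyl)prop-2-ynoate | COC(=O)C#Cc1c(OC)cc(OC)cc1OC | intermediate
11 | methyl (2Z)-3-[3-methoxy-2-(3-methylbut-2-enyl)-5-(triisopropylsilyloxy)phenoxy]-3-(2,4,6-trimethoxyphenyl)prop-2-enoate | COC(=O)/C=C(\Oc1cc(O[Si](C(C)C)(C(C)C)C(C)C)cc(OC)c1CC=C(C)C)c1c(OC)cc(OC)cc1OC | intermediate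
12 | methyl (3S)-3-[3-methoxy-2-(3-methylbut-2-enyl)-5-(triisopropylsilyloxy)phenoxy]-3-(2,4,6-trimethoxyphenyl)propanoate | COc1cc(OC)c([C@H](CC(=O)OC)Oc2cc(O[Si](C(C)C)(C(C)C)C(C)C)cc(OC)c2CC=C(C)C)c(OC)c1 | intermediate
13 | trimethylstannyl (3S)-3-[3-methoxy-2-(3-methylbut-2-enyl)-5-(triisopropylsilyloxy)phenoxy]-3-(2,4,6-trimethoxyphenyl)propanoate | COc1cc(OC)c([C@H](CC(=O)O[Sn](C)(C)C)Oc2cc(O[Si](C(C)C)(C(C)C)C(C)C)cc(OC)c2CC=C(C)C)c(OC)c1 | intermediate
14 | (3S)-3-[3-methoxy-2-(3-methylbut-2-enyl)-5-(triisopropylsilyloxy)phenoxy]-3-(2,4,6-trimethoxyphenyl)propanoic acid | COc1cc(OC)c([C@H](CC(O)=O)Oc2cc(O[Si](C(C)C)(C(C)C)C(C)C)cc(OC)c2CC=C(C)C)c(OC)c1 | intermediate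
15 | (3S)-3-[3-methoxy-2-(3-methylbut-2-enyl)-5-(triisopropylsilyloxy)phenoxy]-3-(2,4,6-trimethoxyphenyl)propanoyl chloride | COc1cc(OC)c([C@H](CC(Cl)=O)Oc2cc(O[Si](C(C)C)(C(C)C)C(C)C)cc(OC)c2CC=C(C)C)c(OC)c1 | intermediate
16 | (2S)-7-methoxy-8-(3-methylbut-2-enyl)-2-(2,4,6-trimethoxyphenyl)-5-(triisopropylsilyloxy)chroman-4-one | COc1cc(OC)c([C@@H]2CC(=O)c3c(O[Si](C(C)C)(C(C)C)C(C)C)cc(OC)c(CC=C(C)C)c3O2)c(OC)c1 | intermediate
17 | (2S)-5-hydroxy-7-methoxy-8-(3-methylbut-2-enyl)-2-(2,4,6-trimethoxyphenyl)chroman-4-one | COc1cc(OC)c([C@@H]2CC(=O)c3c(O)cc(OC)c(CC=C(C)C)c3O2)c(OC)c1 | target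

Total step count: 10.
Longest linear sequence: 9 steps (1 → 2 → 3 → 6 → 7 → 11 → 12 → 14 → 16 → 17); step 5 is the side branch.

Steps most likely to fail

1. Step 9. The Lewis acid may ionise the C2–O1 benzylic ether, whose cation is stabilised by the 2,4,6-trimethoxyphenyl group, faster than ring closure. That would erode the configuration at C2 or expel the phenol. The fallback sets out from 11 and rejoins the route at 16, closing ring C before the stereocentre exists. Enoate 11 is hydrolysed with Me3SnOH through the trimethylstannyl (Z)-enoate F1 to the (Z)-acrylic acid F2. The α-chloroenamine converts this into the (Z)-acryloyl chloride F3, which ZnCl2 (or SnCl4, tolerable once no stereocentre is at stake) cyclises at the same C4–C4a bond to the 5-silyloxy flavone F4. CuH conjugate reduction of the chromone C2=C3 bond (Cu(OAc)2·H2O, DTBM-SEGPHOS, (EtO)2MeSiH, no alcohol) then gives the (2S) silyl enol ether F5, which is hydrolysed on buffered aqueous work-up to 16.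

2. Step 7. Facial discrimination may be poor because the twisted, di-ortho-substituted aryl group and the aryloxy group on C3 are of similar size, and hydride transfer to this hindered, donor-substituted carbon may be slow. The fallback sets out from 11 and rejoins at 12 by resolution instead of asymmetric catalysis. Enoate 11 is reduced without stereocontrol (Cu(OAc)2·H2O, 1,2-bis(diphenylphosphino)benzene, (EtO)2MeSiH, t-BuOH, toluene) to the racemic ester F6. The enantiomers are separated by preparative chromatography on a chiral stationary phase (amylose tris(3,5-dimethylphenylcarbamate), CO2/MeOH); the (3S)-ester is 12 and the (3R)-ester F7 is set aside.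

3. Step 6. Conjugate addition to the electron-rich, hindered ynoate may be slow enough to require temperatures at which silyl transfer between phenoxides or E/Z equilibration sets in. The fallback sets out from 10 and rejoins at 11, replacing the uncatalysed addition by a copper-catalysed vinylic substitution. Ynoate 10 is hydroiodinated by anti addition (NaI, AcOH, 70 °C) to the (Z)-β-iodo enoate F8. Phenol 7 is then coupled to it in an Ullmann-type C–O coupling (CuI, N,N-dimethylglycine, Cs2CO3, 1,4-dioxane, 60 °C), which should retain the alkene geometry and give 11.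

Further compounds
F1 | step 9 | trimethylstannyl (2Z)-3-[3-methoxy-2-(3-methylbut-2-enyl)-5-(triisopropylsilyloxy)phenoxy]-3-(2,4,6-trimethoxyphenyl)prop-2-enoate | C[Sn](C)(C)OC(=O)/C=C(\Oc1cc(O[Si](C(C)C)(C(C)C)C(C)C)cc(OC)c1CC=C(C)C)c1c(OC)cc(OC)cc1OC
F2 | step 9 | (2Z)-3-[3-methoxy-2-(3-methylbut-2-enyl)-5-(triisopropylsilyloxy)phenoxy]-3-(2,4,6-trimethoxyphenyl)prop-2-enoic acid | OC(=O)/C=C(\Oc1cc(O[Si](C(C)C)(C(C)C)C(C)C)cc(OC)c1CC=C(C)C)c1c(OC)cc(OC)cc1OC
F3 | step 9 | (2Z)-3-[3-methoxy-2-(3-methylbut-2-enyl)-5-(triisopropylsilyloxy)phenoxy]-3-(2,4,6-trimethoxyphenyl)prop-2-enoyl chloride | ClC(=O)/C=C(\Oc1cc(O[Si](C(C)C)(C(C)C)C(C)C)cc(OC)c1CC=C(C)C)c1c(OC)cc(OC)cc1OC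
F4 | step 9 | 7-methoxy-8-(3-methylbut-2-enyl)-2-(2,4,6-trimethoxyphenyl)-5-(triisopropylsilyloxy)chromen-4-one | COc1cc(OC)c(C2=CC(=O)c3c(O[Si](C(C)C)(C(C)C)C(C)C)cc(OC)c(CC=C(C)C)c3O2)c(OC)c1
F5 | step 9 | (2S)-4-[diethoxy(methyl)silyloxy]-7-methoxy-8-(3-methylbut-2-enyl)-2-(2,4,6-trimethoxyphenyl)-5-(triisopropylsilyloxy)-2H-chromene | COc1cc(OC)c([C@@H]2C=C(O[Si](C)(OCC)OCC)c3c(O[Si](C(C)C)(C(C)C)C(C)C)cc(OC)c(CC=C(C)C)c3O2)c(OC)c1
F6 | step 7 | methyl rac-3-[3-methoxy-2-(3-methylbut-2-enyl)-5-(triisopropylsilyloxy)phenoxy]-3-(2,4,6-trimethoxyphenyl)propanoate | COc1cc(OC)c(C(CC(=O)OC)Oc2cc(O[Si](C(C)C)(C(C)C)C(C)C)cc(OC)c2CC=C(C)C)c(OC)c1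
F7 | step 7 | methyl (3R)-3-[3-methoxy-2-(3-methylbut-2-enyl)-5-(triisopropylsilyloxy)phenoxy]-3-(2,4,6-trimethoxyphenyl)propanoate | COc1cc(OC)c([C@@H](CC(=O)OC)Oc2cc(O[Si](C(C)C)(C(C)C)C(C)C)cc(OC)c2CC=C(C)C)c(OC)c1
F8 | step 6 | methyl (2Z)-3-iodo-3-(2,4,6-trimethoxyphenyl)prop-2-enoate | COC(=O)/C=C(\I)c1c(OC)cc(OC)cc1OC
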